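**Retrosynthetic overview**
- The target flavonol comes from BCl3 unmasking (5-O-methyl and both benzyl groups) of the 3-hydroxy-5,6,7,8-tetramethoxy-3',4'-dibenzyloxyflavone, which comes from the 3-iodoflavone by exchanging C3–I for C3–OH.
- The 3-iodoflavone comes from an aryl alkynyl ketone by ICl-induced 6-endo-dig closure of ring C (O1–C2 bond formed, one ortho O-methyl lost).
- The ynone comes from a one-pot union of iodopentamethoxybenzene, carbon monoxide (which becomes C4) and 3,4-dibenzyloxyphenylacetylene, forming C4a–C4 and C4–C3.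
- Structural feature used: the C4 carbonyl carbon sits between the fully substituted ring A (at C4a) and C3, and a pentamethoxyphenyl group is symmetric about its C4a–C7 axis, so either ortho oxygen can become O1 while the other ends as the 5-OH.
- Ring order: rings A and B are bought as benzenes; ring C is the only ring made, and it closes after the key step.

Key step: step 5

Remark: the target has no stereocentre, so no stereocontrol is needed; 1,2,3,4-tetramethoxybenzene, 3,4-bis(benzyloxy)benzaldehyde and carbon monoxide are taken as purchased.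

**Route**

Step 1
Reactants: 1 1,2,3,4-tetramethoxybenzene
Product: 4 2,3,4,5-tetramethoxyphenol, via aryllithium 2 (not isolated), via dimethyl arylboronate 3 (not isolated)
Conditions: n-BuLi, TMEDA, THF, 0 °C; B(OMe)3, −78 °C → rt; 30% H2O2, AcOH, 0 °C → rt
Reagents that add atoms: hydrogen peroxide, OO (phenol oxygen of 4); n-butyllithium, [Li]CCCC (lithium of 2); trimethyl borate, COB(OC)OC (boron and methoxy groups of 3)
Why: Directed ortho-metalation beside a terminal methoxy group (the two free positions are equivalent), borylation of the aryllithium and peroxide oxidation of the C–B bond is a standard way to turn an aryl C–H into a phenol.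

Step 2
Reactants: 4 2,3,4,5-tetramethoxyphenol
Product: 5 pentamethoxybenzene
Conditions: MeI, K2CO3, acetone, reflux, under argon
Reagents that add atoms: iodomethane, CI
Why: Williamson O-methylation of the phenoxide is reliable, and working under argon keeps the electron-rich phenol from air oxidation to a quinone.

Step 3
Reactants: 5 pentamethoxybenzene
Product: 6 1-iodo-2,3,4,5,6-pentamethoxybenzene
Conditions: NIS, TFA (cat.), MeCN, rt, dark
Reagents that add atoms: N-iodosuccinimide, O=C1CCC(=O)N1I
Why: Electrophilic aromatic iodination with acid-activated NIS has only one position to attack, and that position is activated by two ortho and one para methoxy groups.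

Step 4
Reactants: 7 3,4-bis(benzyloxy)benzaldehyde
Product: 8 4-ethynyl-1,2-bis(benzyloxy)benzene
Conditions: dimethyl (1-diazo-2-oxopropyl)phosphonate, K2CO3, MeOH/THF, 0 °C → rt
Reagents that add atoms: dimethyl (1-diazo-2-oxopropyl)phosphonate, CC(=O)C(=[N+]=[N-])P(=O)(OC)OC (supplies the terminal alkyne carbon)
Why: The Ohira–Bestmann (Seyferth–Gilbert) homologation converts aryl aldehydes into terminal alkynes under mild carbonate conditions that leave benzyl ethers untouched.

Step 5
Reactants: 6 1-iodo-2,3,4,5,6-pentamethoxybenzene, 8 4-ethynyl-1,2-bis(benzyloxy)benzene, 9 carbon monoxide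
Product: 10 3-[3,4-bis(benzyloxy)phenyl]-1-(pentamethoxyphenyl)prop-2-yn-1-one
Conditions: PdCl2(PPh3)2 (cat.), CuI (cat.), Et3N, THF, CO (balloon, raised to about 5 bar if needed), rt → 50 °C, degassed
Reagents that add atoms: none
Why: PdCl2(PPh3)2 is reduced in the flask to zerovalent palladium, which inserts into the C–I bond of 6; CO then inserts into the crowded aryl–palladium bond to give an aroylpalladium iodide, the copper acetylide formed from 8, CuI and Et3N transmetalates, and reductive elimination releases ynone 10, so C4a–C4 and C4–C3 are both made in one catalytic turnover. The closest known reaction type is the carbonylative Sonogashira coupling of aryl iodides with terminal alkynes under CO to give aryl alkynyl ketones. No ring is closed and no stereocentre is formed in this step. The selectivity needed is carbonylative over direct alkynylation and over alkyne homocoupling: the two ortho methoxy groups slow transmetalation at the aryl–palladium stage so that CO insertion, which relieves the crowding, should win, a higher CO pressure reinforces this, and exclusion of oxygen suppresses the diyne. Site selectivity is not an issue because 6 has one C–I bond and no C–H bond.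

Step 6
Reactants: 10 3-[3,4-bis(benzyloxy)phenyl]-1-(pentamethoxyphenyl)prop-2-yn-1-one
Product: 11 2-[3,4-bis(benzyloxy)phenyl]-3-iodo-5,6,7,8-tetramethoxy-4H-chromen-4-one
Conditions: ICl (1.2–1.5 equiv), CH2Cl2, −78 °C → rt; aq. Na2S2O3
Reagents that add atoms: iodine monochloride, ClI
Why: In this ICl-induced electrophilic cyclisation of an ortho-methoxyaryl ynone, iodonium activation of the alkyne, 6-endo-dig attack of an ortho methoxy oxygen at the aryl-bearing alkyne carbon and chloride demethylation of the oxonium ion should give the 3-iodochromone, the two ortho methoxy groups being equivalent by symmetry.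

Step 7
Reactants: 11 2-[3,4-bis(benzyloxy)phenyl]-3-iodo-5,6,7,8-tetramethoxy-4H-chromen-4-one
Product: 14 2-[3,4-bis(benzyloxy)phenyl]-3-hydroxy-5,6,7,8-tetramethoxy-4H-chromen-4-one, via chromen-3-ylmagnesium chloride 12 (not isolated), via dimethyl chromen-3-ylboronate 13 (not isolated)
Conditions: i-PrMgCl·LiCl, THF, −40 °C; B(OMe)3, −40 → 0 °C; 30% H2O2, AcOH, 0 °C → rt
Reagents that add atoms: hydrogen peroxide, OO (3-hydroxyl oxygen of 14); isopropylmagnesium chloride, CC(C)[Mg]Cl (MgCl of 12); trimethyl borate, COB(OC)OC (B(OMe)2 of 13)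
Why: Iodine–magnesium exchange of the β-oxygenated α-iodoenone should give a C3 alkenylmagnesium species that persists at low temperature, and its borylation followed by peroxide oxidation of the C–B bond delivers the enol, here the flavonol, as in metalation–borylation–oxidation of C3-metalated flavones.

Step 8
Reactants: 14 2-[3,4-bis(benzyloxy)phenyl]-3-hydroxy-5,6,7,8-tetramethoxy-4H-chromen-4-one
Product: 15 3,5,3',4'-tetrahydroxy-6,7,8-trimethoxyflavone
Conditions: BCl3 (excess), pentamethylbenzene, CH2Cl2, −78 → 0 °C; aq. HCl work-up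
Reagents that add atoms: none
Why: In this Lewis acid ether cleavage, BCl3 with a cation scavenger removes aryl benzyl ethers at low temperature and, through chelation to the C4 carbonyl, should cleave only the peri 5-O-methyl group, leaving the 6-, 7- and 8-methoxy groups.

**Compound list**
1 | 1,2,3,4-tetramethoxybenzene | COc1ccc(OC)c(OC)c1OC | starting material
2 | (2,3,4,5-tetramethoxyphenyl)lithium | [Li]c1cc(OC)c(OC)c(OC)c1OC | intermediate
3 | dimethyl (2,3,4,5-tetramethoxyphenyl)boronate | COB(OC)c1cc(OC)c(OC)c(OC)c1OC | intermediate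
4 | 2,3,4,5-tetramethoxyphenol | Oc1cc(OC)c(OC)c(OC)c1OC | intermediate
5 | pentamethoxybenzene | COc1cc(OC)c(OC)c(OC)c1OC | intermediate
6 | 1-iodo-2,3,4,5,6-pentamethoxybenzene | COc1c(OC)c(OC)c(I)c(OC)c1OC | intermediate
7 | 3,4-bis(benzyloxy)benzaldehyde | O=Cc1ccc(OCc2ccccc2)c(OCc2ccccc2)c1 | starting material
8 | 4-ethynyl-1,2-bis(benzyloxy)benzene | C#Cc1ccc(OCc2ccccc2)c(OCc2ccccc2)c1 | intermediate
9 | carbon monoxide | [C-]#[O+] | starting material
10 | 3-[3,4-bis(benzyloxy)phenyl]-1-(pentamethoxyphenyl)prop-2-yn-1-one | COc1c(OC)c(OC)c(C(=O)C#Cc2ccc(OCc3ccccc3)c(OCc3ccccc3)c2)c(OC)c1OC | intermediate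
11 | 2-[3,4-bis(benzyloxy)phenyl]-3-iodo-5,6,7,8-tetramethoxy-4H-chromen-4-one | COc1c(OC)c(OC)c2c(=O)c(I)c(-c3ccc(OCc4ccccc4)c(OCc4ccccc4)c3)oc2c1OC | intermediate
12 | {2-[3,4-bis(benzyloxy)phenyl]-5,6,7,8-tetramethoxy-4-oxo-4H-chromen-3-yl}magnesium chloride | COc1c(OC)c(OC)c2c(=O)c([Mg]Cl)c(-c3ccc(OCc4ccccc4)c(OCc4ccccc4)c3)oc2c1OC | intermediate
13 | dimethyl {2-[3,4-bis(benzyloxy)phenyl]-5,6,7,8-tetramethoxy-4-oxo-4H-chromen-3-yl}boronate | COc1c(OC)c(OC)c2c(=O)c(B(OC)OC)c(-c3ccc(OCc4ccccc4)c(OCc4ccccc4)c3)oc2c1OC | intermediate
14 | 2-[3,4-bis(benzyloxy)phenyl]-3-hydroxy-5,6,7,8-tetramethoxy-4H-chromen-4-one | COc1c(OC)c(OC)c2c(=O)c(O)c(-c3ccc(OCc4ccccc4)c(OCc4ccccc4)c3)oc2c1OC | intermediate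
15 | 3,5,3',4'-tetrahydroxy-6,7,8-trimethoxyflavone | COc1c(OC)c(O)c2c(=O)c(O)c(-c3ccc(O)c(O)c3)oc2c1OC | target

**Step count**
Total steps: 8. Longest linear sequence: 7 (steps 1, 2, 3, 5, 6, 7, 8); the alkyne branch (step 4) joins at step 5.

**Steps most likely to fail**

Step 5. Oxidative addition into the electron-rich, doubly ortho-flanked C–I bond may be slow, so that oxidative dimerisation of the alkyne and non-carbonylative coupling use up the alkyne before CO is incorporated. The fallback sets out from 5 (with 8) and returns at 10, replacing CO gas by CO2 as the one-carbon source. Deprotonation of 5 at its single C–H with n-BuLi (THF, 0 °C) should give (pentamethoxyphenyl)lithium F1. Carboxylation with CO2 and acidification should give 2,3,4,5,6-pentamethoxybenzoic acid F2. Oxalyl chloride with catalytic DMF in CH2Cl2 should give 2,3,4,5,6-pentamethoxybenzoyl chloride F3. Acyl Sonogashira coupling of F3 with 8 (PdCl2(PPh3)2, CuI, Et3N, THF, rt) should give 10 through the same aroylpalladium species.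

Step 7. The C3-magnesiated chromone may open ring C by β-elimination of the ring phenoxide, or be protonated before it is borylated, giving net reduction. The fallback sets out from 11 and returns at 14 without any C3 carbanion. Miyaura borylation of the alkenyl iodide (B2pin2, PdCl2(dppf), KOAc, dioxane, 80 °C) should give 2-[3,4-bis(benzyloxy)phenyl]-5,6,7,8-tetramethoxy-3-(4,4,5,5-tetramethyl-1,3,2-dioxaborolan-2-yl)-4H-chromen-4-one F4. Mild oxidation of F4 with NaBO3·4H2O in THF/water at rt should give 14.

Step 8. The 5-O-boron chelate may go on to cleave the adjacent 6-O-methyl group, and benzyl cations may C-alkylate the electron-rich rings. The fallback sets out from 14 and returns at 15, separating the two deprotections. Hydrogenolysis (H2, Pd/C, EtOAc/MeOH, rt) should remove both benzyl groups and give 3,3',4'-trihydroxy-5,6,7,8-tetramethoxyflavone F5. Acid-mediated selective 5-O-demethylation of F5 (conc. HCl, EtOH, reflux), which is driven by the protonated C4 carbonyl and is known to spare the 6-, 7- and 8-methoxy groups of 5,6,7,8-tetramethoxyflavones, should give 15.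

**Further compounds**
F1 | step 5 | (pentamethoxyphenyl)lithium | [Li]c1c(OC)c(OC)c(OC)c(OC)c1OC
F2 | step 5 | 2,3,4,5,6-pentamethoxybenzoic acid | COc1c(OC)c(OC)c(C(=O)O)c(OC)c1OC
F3 | step 5 | 2,3,4,5,6-pentamethoxybenzoyl chloride | COc1c(OC)c(OC)c(C(=O)Cl)c(OC)c1OC
F4 | step 7 | 2-[3,4-bis(benzyloxy)phenyl]-5,6,7,8-tetramethoxy-3-(4,4,5,5-tetramethyl-1,3,2-dioxaborolan-2-yl)-4H-chromen-4-one | COc1c(OC)c(OC)c2c(=O)c(B5OC(C)(C)C(C)(C)O5)c(-c3ccc(OCc4ccccc4)c(OCc4ccccc4)c3)oc2c1OC
F5 | step 8 | 3,3',4'-trihydroxy-5,6,7,8-tetramethoxyflavone | COc1c(OC)c(OC)c2c(=O)c(O)c(-c3ccc(O)c(O)c3)oc2c1OC
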